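## Analysis of the target

The target 22 is a flavone: a 4H-chromen-4-one (ring A fused to the pyranone ring C) with a phenyl ring B on C2. It has no stereocenter and no stereogenic double bond, so the whole problem is one of substitution pattern. Every position that can carry oxygen does: ring A is fully substituted with OH on C5 and C7 alternating with OMe on C6 and C8, ring C has OMe on C3, and ring B is a 2',5'-dihydroxy-4'-methoxyphenyl group, that is, a methoxyhydroquinone. The sensitive parts are this hydroquinone, which air and base turn into the quinone, and the electron-rich 5,7-dihydroxy-6,8-dimethoxy ring A; four methyl ethers must also survive while four phenols are set free. The difficulty lies in the hexasubstituted ring A, where free and methylated oxygens alternate so that neither selective methylation nor selective demethylation of a common polyphenol will do, and in bringing the 3-methoxy group and the ortho-substituted ring B onto C2–C3. The strategy rests on the O1–C8a bond. C8a stands para to the C6 methoxy and ortho to the C8 methoxy group, so it is the most electrophilic carbon of an oxidised ring A. When O1 is taken off C8a, ring A becomes a pentasubstituted arene with a single C–H that can be made from syringol 1, and O1 is recognised as the C2 oxygen of a 1,3-diketone.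

## Retrosynthetic reasoning

**22 ⇒ 21 ⇒ 20 (protecting groups).** The last two operations only uncover phenols. In 20 the C5 and C7 oxygens are benzyl ethers and the C2' and C5' oxygens are pivalate esters. The esters are cut first, by transesterification, to give 21. The benzyl ethers go last, by hydrogenolysis, so that 22 with its four free phenols forms under neutral, reducing conditions and never meets base or an oxidant. Benzyl against methyl gives exactly the differentiation that the OH/OMe alternation of ring A demands, and the two acyl groups on ring B have a second task in the key step.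

**20 ⇒ 19 (O1–C8a, the key disconnection).** The bond between the ring oxygen and ring A is cut, which opens ring C to the 1,3-diketone 19, written as the enol whose hydroxyl sits on C2. The classical cut at O1–C2 would need a hydroxyl on C8a before ring closure, hence a hexasubstituted ring A ketone with three differentiated kinds of oxygen. The cut at O1–C8a leaves ring A of 19 pentasubstituted, with its single C–H on the very carbon that must be oxygenated. The forward reaction has to remove two hydrogen atoms, the enol O–H and the C8a–H, and join the two atoms; this is done at an anode. Ring A must be the part that is oxidised and attacked, which is why ring B carries electron-withdrawing pivalates while ring A keeps four ether oxygens. It cannot be taken for granted that 20 is harder to oxidise than 19, so the charge passed is limited.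

**19 ⇒ 12 + 18 (C2–C3).** The diketone is cut between the methoxy-bearing carbon and the carbonyl next to ring B. This gives the ring A α-methoxy ketone 12 as the enolate partner and the ring B acid chloride 18 as the acyl donor. The opposite polarity would place an enolisable ketone ortho to an aryl ester on ring B and invite acyl migration. As chosen, the only enolisable position of either partner is the methoxymethyl group of 12. The forward reaction must be a C-acylation that spares the pivalates, which a magnesium enolate formed by soft enolisation should achieve. The 3-methoxy group of the flavone is carried in with 12, so C3 needs no later oxidation.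

**12 ⇒ 8 + 10 (aryl–carbonyl bond).** The ketone is cut between ring A and its carbonyl carbon. This gives the aryl bromide 8, used as the aryllithium 11, and the Weinreb amide 10, which is one step from the acid chloride 9. A Lewis-acid acyl shift from oxygen to carbon starting from 6 would be shorter on paper, but the Lewis acid would strip the benzyl ether that lies between two methoxy groups. The anionic route runs at −78 °C, and the position of the bromine fixes where the acyl group enters.

**8 ⇒ 7 ⇒ 6 (O–benzyl and C–Br).** The second benzyl group is removed to the bromophenol 7, and the bromine is removed to the phenol 6. In 6 the hydroxyl is the strongest director, and its para position and one ortho position are occupied. The free ortho position is the carbon that must carry the acyl group, so a phenol-directed ortho-bromination sets the last substituent of ring A.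

**6 ⇒ 3 ⇒ 2 ⇒ 1 (C–O, C–Br, O–benzyl).** The hydroxyl of 6 is traced back to the bromine of 3 (exchange to 4, borylation to 5, oxidation). The bromine of 3 comes from electrophilic bromination of 2 ortho to a methoxy group, and 2 from benzylation of syringol 1. Syringol supplies the C6–OMe/C7–O/C8–OMe triad of the target with the C7 oxygen already differentiated from its two methylated neighbours, which is the reason for starting there.

**18 ⇒ 17 ⇒ 15 ⇒ 13 (ring B).** The acid chloride 18 comes from the acid 17, and 17 from the dihydroxy acid 15 by pivaloylation (the carboxyl group is acylated in passing to 16 and released on work-up). 15 is cut at the C5–O bond of the benzoic acid (C5' of the target). An Elbs hydroxylation of the commercial salicylic acid 13 places the new oxygen para to the existing hydroxyl through the sulfate 14. The carboxyl carbon, the methoxy group and both hydroquinone oxygens of ring B are then in place after one step.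

## Alternatives that were turned down

**Alternative 1:** Ring A is opened at C4a–C8a, the bond that chalcone synthase makes, which leads back to an open polyketide chain stored as the 4-hydroxy-2-pyrone A2.
- Forward key step: Mg(OMe)2 in methanol would open the lactone of A2, and in the resulting chain the C4a methylene would attack the ester carbon in a Claisen condensation to give the acylphloroglucinol chalcone A1. An oxidative closure of O1–C2 and removal of the benzyl groups would have to follow.
- For it: ring A is born with all its oxygens. The trihydroxydimethoxyphenyl ring of A1 is symmetric, so either ortho hydroxyl closes ring C to the same 5,7-dihydroxy-6,8-dimethoxy pattern. On this point it is stronger than the chosen route, which has to build the alternating pattern by stepwise aromatic substitution.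
- Against it: A2 is a densely oxygenated nine-carbon chain with two methoxylated ring carbons and an α-methoxy enone, and its preparation alone would cost more steps than the chosen route spends to reach 19. The opened chain can also fold by aldol attack of C8 on the C4 carbonyl, and the α-methoxy enone can take up methoxide. A1 carries a hexasubstituted ring with three free phenols that oxidises in air. Ring C must then still be closed and dehydrogenated.
- Comparison: the chosen route gives up the gain in skeletal bonds, but it starts from arenes that already hold the oxygens and makes ring C and the flavone in one step.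

**Alternative 2:** Ring B is dissected into an alkyne, an alkenylcarbene and one CO, that is, at C5'–C6', C1'–C2' and C2'–C3'.
- Forward key step: the 2-ethynylchromone A4 and the chromium carbene complex A5, (CO)5Cr=C(OMe)C(OMe)=CH2, would undergo a Dötz benzannulation. Oxidative work-up with (NH4)2Ce(NO3)6 would give the quinone A3, to be reduced to the hydroquinone and debenzylated.
- For it: three C–C bonds and a ring in one step, against one C–O bond in the chosen step. The reaction type is well documented, with dependable regiochemistry for terminal alkynes (the substituted alkyne carbon ends next to the carbonyl-derived oxygen). Ring B arrives exactly at the quinone/hydroquinone oxidation level with the C4' methoxy placed by the carbene. On bond count and on precedent it is the stronger proposal.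
- Against it: A4 already contains the complete, fully oxygenated chromone, so the real difficulty of the target (ring A and the O1–C8a/C3–OMe region) is only moved into a long conventional synthesis of A4. The alkyne of A4 is conjugated to the pyranone and electron-poor, a class that tends to give cyclobutenones, furans or indenes in place of the phenol. A5 is a sensitive reagent needed in stoichiometric amount. The cerium oxidant meets a tetraalkoxy ring A with two benzyl ethers.
- Comparison: the chosen route assembles the entire carbon skeleton by one C-acylation of two simple arenes, and it has a known fallback from the same intermediates.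

**Alternative 3:** Ring C is cut three times, at O1–C8a, C4–C4a and O1–C2, into a ring A aryne and an arylpropiolate.
- Forward key step: CsF would release the aryne from the silyl triflate A7, and the cesium salt of the propiolic acid A8 would add through oxygen. The aryl anion would take over the acyl group (net insertion into the C–O bond), and the phenoxide so formed would close onto the ynone to give the flavone A6.
- For it: three bonds and ring C in one convergent, metal-free operation of a known reaction type, which is more than the chosen step achieves.
- Against it: both aryne carbons are flanked by oxygen substituents (pivaloyloxy at C5, methoxy at C8). The sense of addition depends only on the small difference between these two groups, so a mixture of the 5-pivaloyloxy-8-methoxy flavone and the reversed one is to be expected. A7 is a hexasubstituted benzene whose synthesis is longer than that of 12. A6 has hydrogen on C3, so the 3-methoxy group must be added afterwards by C3 oxygenation and methylation in the presence of the other protected phenols.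
- Comparison: in the chosen route the 3-methoxy group comes with the methoxyacetyl unit, and the position of ring closure is fixed because C8a is the only C–H of ring A. The price is a key step without direct precedent.

Key step: step 12

Remark on the chemistry: 19 is one compound that exists as a diketo/enol mixture. It is written as the (E)-enol that cyclises; the C2 stereocenter of its diketo form is configurationally labile and is lost in step 12, so no stereodescriptor applies.

## Route

Step 1
Reactants: 1 2,6-dimethoxyphenol (syringol)
Product: 2 2-(benzyloxy)-1,3-dimethoxybenzene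
Conditions: BnBr, K2CO3, DMF, 60 °C
Reagents that add atoms: benzyl bromide BrCc1ccccc1
Why: Williamson ether synthesis; the hindered but acidic phenoxide of 1 should be alkylated cleanly by the reactive benzylic halide in DMF.

Step 2
Reactants: 2 2-(benzyloxy)-1,3-dimethoxybenzene
Product: 3 2-(benzyloxy)-4-bromo-1,3-dimethoxybenzene
Conditions: NBS (1.0 equiv), MeCN, 0 °C → rt
Reagents that add atoms: N-bromosuccinimide O=C1CCC(=O)N1Br
Why: Electrophilic aromatic bromination; the central benzyloxy group is twisted out of conjugation by its two neighbours, so the two methoxy groups direct to C4 (ortho to one, para to the other), as in 1,2,3-trimethoxybenzene, and one equivalent of NBS at low temperature should stop at the monobromide.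

Step 3
Reactants: 3 2-(benzyloxy)-4-bromo-1,3-dimethoxybenzene
Product: 6 3-(benzyloxy)-2,4-dimethoxyphenol, via aryllithium 4 (not isolated), via dimethyl arylboronate 5 (not isolated)
Conditions: nBuLi, THF, −78 °C; B(OMe)3, −78 °C → rt; AcOH, 30% aq. H2O2, 0 °C → rt
Reagents that add atoms: n-butyllithium [Li]CCCC (Li, kept only in 4); trimethyl borate COB(OC)OC (B(OMe)2, kept only in 5); hydrogen peroxide OO (the phenol oxygen)
Why: Bromine–lithium exchange, borylation and oxidative C–B to C–O migration replace bromine by hydroxyl at the same carbon, so the regiochemistry of step 2 is kept; buffering with AcOH should keep the electron-rich phenol from further oxidation.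

Step 4
Reactants: 6 3-(benzyloxy)-2,4-dimethoxyphenol
Product: 7 3-(benzyloxy)-6-bromo-2,4-dimethoxyphenol
Conditions: NBS (1.0 equiv), iPr2NH (10 mol %), CH2Cl2, −20 °C → 0 °C
Reagents that add atoms: N-bromosuccinimide O=C1CCC(=O)N1Br
Why: Amine-catalysed ortho-bromination of a phenol; the hydroxyl is the strongest donor, its para position (C4, methoxy) and one ortho position (C2, methoxy) are blocked, and the hydrogen-bonded N-bromoamine should deliver bromine to the remaining ortho carbon C6.

Step 5
Reactants: 7 3-(benzyloxy)-6-bromo-2,4-dimethoxyphenol
Product: 8 2,4-bis(benzyloxy)-1-bromo-3,5-dimethoxybenzene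
Conditions: BnBr, K2CO3, DMF, 50 °C
Reagents that add atoms: benzyl bromide BrCc1ccccc1
Why: Williamson ether synthesis on an ortho-bromophenoxide; no other acidic or nucleophilic site is present.

Step 6
Reactants: 9 methoxyacetyl chloride
Product: 10 N,2-dimethoxy-N-methylacetamide
Conditions: MeNH(OMe)·HCl, Et3N (2.2 equiv), CH2Cl2, 0 °C → rt
Reagents that add atoms: N,O-dimethylhydroxylamine hydrochloride CNOC.Cl
Why: N-acylation of N,O-dimethylhydroxylamine by the acid chloride (Weinreb amide formation), with Et3N taking up both equivalents of HCl.

Step 7
Reactants: 8 2,4-bis(benzyloxy)-1-bromo-3,5-dimethoxybenzene; 10 N,2-dimethoxy-N-methylacetamide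
Product: 12 1-[2,4-bis(benzyloxy)-3,5-dimethoxyphenyl]-2-methoxyethan-1-one, via aryllithium 11 (not isolated)
Conditions: nBuLi, THF, −78 °C; then 10, −78 °C → 0 °C; 1 M HCl
Reagents that add atoms: n-butyllithium [Li]CCCC (Li, kept only in 11)
Why: Bromine–lithium exchange at −78 °C is faster than benzylic deprotonation, and the aryllithium adds only once to the Weinreb amide because the chelated tetrahedral adduct survives until the acidic quench (Weinreb ketone synthesis); the acyl group enters exactly where the bromine stood.

Step 8
Reactants: 13 2-hydroxy-4-methoxybenzoic acid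
Product: 15 2,5-dihydroxy-4-methoxybenzoic acid, via aryl sulfate 14 (not isolated)
Conditions: K2S2O8, aq. NaOH, 0 °C → rt; then HCl, extraction of unreacted 13; aq. HCl, 85 °C
Reagents that add atoms: potassium peroxodisulfate [K+].[K+].[O-]S(=O)(=O)OOS(=O)(=O)[O-]
Why: Elbs persulfate oxidation; the phenoxide of 13 attacks the peroxide oxygen through its para carbon, which is also ortho to the methoxy group, to give the aryl sulfate 14, and acid hydrolysis releases the hydroquinone. The sulfate shields the new oxygen from further oxidation until the oxidant is gone.

Step 9
Reactants: 15 2,5-dihydroxy-4-methoxybenzoic acid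
Product: 17 4-methoxy-2,5-bis(pivaloyloxy)benzoic acid, via mixed pivalic anhydride 16 (not isolated)
Conditions: PivCl (3.5 equiv), pyridine, DMAP (cat.), CH2Cl2, 0 °C → rt; then H2O, THF, rt
Reagents that add atoms: pivaloyl chloride CC(C)(C)C(=O)Cl; water O (carboxyl oxygen after hydrolysis of 16)
Why: DMAP-catalysed O-acylation of both phenols; the carboxyl group is acylated as well to the mixed anhydride 16, which the aqueous work-up should hydrolyse selectively because an anhydride is far more labile than the hindered aryl pivalates.

Step 10
Reactants: 17 4-methoxy-2,5-bis(pivaloyloxy)benzoic acid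
Product: 18 4-methoxy-2,5-bis(pivaloyloxy)benzoyl chloride
Conditions: (COCl)2, DMF (cat.), CH2Cl2, 0 °C → rt
Reagents that add atoms: oxalyl chloride O=C(Cl)C(Cl)=O
Why: Acid chloride formation through the chloroiminium salt from DMF and (COCl)2 under neutral conditions that leave aryl pivalates untouched; 2-acyloxybenzoyl chlorides are stable compounds.

Step 11
Reactants: 12 1-[2,4-bis(benzyloxy)-3,5-dimethoxyphenyl]-2-methoxyethan-1-one; 18 4-methoxy-2,5-bis(pivaloyloxy)benzoyl chloride
Product: 19 1-[2,4-bis(benzyloxy)-3,5-dimethoxyphenyl]-2-methoxy-3-[4-methoxy-2,5-bis(pivaloyloxy)phenyl]propane-1,3-dione, written as its (E)-enol (hydroxyl on the carbon next to ring B, cis to the ring A carbonyl)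
Conditions: MgBr2·OEt2 (2.5 equiv), iPr2NEt (3 equiv), CH2Cl2, 0 °C → rt; 1 M HCl work-up
Reagents that add atoms: none
Why: Soft enolisation and C-acylation; MgBr2 chelates the ketone and its α-methoxy oxygen so that iPr2NEt can deprotonate the only enolisable position, and the magnesium enolate is acylated on carbon by the aroyl chloride. The product is held as its magnesium chelate, which stops a second acylation, and the bulky pivalate ortho to the new ketone should resist acyl transfer.

Step 12
Reactants: 19 1-[2,4-bis(benzyloxy)-3,5-dimethoxyphenyl]-2-methoxy-3-[4-methoxy-2,5-bis(pivaloyloxy)phenyl]propane-1,3-dione ((E)-enol)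
Product: 20 2-[5,7-bis(benzyloxy)-3,6,8-trimethoxy-4-oxo-4H-chromen-2-yl]-5-methoxy-1,4-phenylene bis(2,2-dimethylpropanoate)
Conditions: graphite anode, Pt cathode, undivided cell, constant current (5 mA cm−2, 2.2 F mol−1), Bu4NPF6 (0.1 M), HFIP/CH2Cl2 (4:1), 20 °C
Reagents that add atoms: none
Why: Proposed new method: the anode takes one electron from 19, either from the tetraalkoxy ring A or from the enol π system, and both radical cations lead to the same O1–C8a bond, because the oxygen on C2 (the enol hydroxyl, or the carbonyl oxygen of the diketo form followed by loss of the C3 proton) is the only nucleophile that can reach ring A through a six-membered transition state; a second electron and two protons are then lost to restore aromaticity, and HFIP is reduced to H2 at the cathode. The closest known reaction type is anodic dehydrogenative C–O cyclisation onto arenes, as in benzoxazoles from anilides and benzocoumarins from biaryl-2-carboxylic acids, and on the chemical side the FeCl3-mediated closure of electron-rich α-aryl ketones to benzofurans; closure of a chromone by a 1,3-diketone oxygen in this way has not been shown. Ring C closes in a six-membered mode, 6-endo-trig with respect to the C4a–C8a π bond of the arene. No stereocenter is formed. The step needs regioselectivity for C8a, chemoselectivity for ring A over ring B, and a stop after two electrons. C8a is the only C–H of ring A and carries much of the positive charge of the radical cation, being para to the C6 methoxy and ortho to the C8 methoxy group, whereas the other ortho carbon, C5, bears a benzyloxy group and cannot rearomatise after ipso attack without losing benzyl. Ring B is kept out because its two pivalates raise its oxidation potential and because its free ortho carbon C6' is meta to its only methoxy group. HFIP stabilises the radical cation and is too weak a nucleophile to compete with the internal oxygen, and the charge is limited because 20, although a vinylogous ester, still carries an electron-rich ring A.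

Step 13
Reactants: 20 2-[5,7-bis(benzyloxy)-3,6,8-trimethoxy-4-oxo-4H-chromen-2-yl]-5-methoxy-1,4-phenylene bis(2,2-dimethylpropanoate)
Product: 21 5,7-bis(benzyloxy)-2-(2,5-dihydroxy-4-methoxyphenyl)-3,6,8-trimethoxy-4H-chromen-4-one
Conditions: K2CO3 (2 equiv), MeOH/THF (degassed), argon, 0 °C → rt; then AcOH
Reagents that add atoms: none
Why: Base-mediated transesterification; phenoxides are good leaving groups, so methoxide should remove even the hindered pivalates at room temperature while benzyl ethers, methyl ethers and the chromone stay intact. Exclusion of air keeps the hydroquinone from going to the quinone.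

Step 14
Reactants: 21 5,7-bis(benzyloxy)-2-(2,5-dihydroxy-4-methoxyphenyl)-3,6,8-trimethoxy-4H-chromen-4-one
Product: 22 5,7-dihydroxy-2-(2,5-dihydroxy-4-methoxyphenyl)-3,6,8-trimethoxy-4H-chromen-4-one (5,7,2',5'-tetrahydroxy-3,6,8,4'-tetramethoxyflavone)
Conditions: H2 (1 atm), 10% Pd/C, EtOAc/MeOH, rt
Reagents that add atoms: none
Why: Catalytic hydrogenolysis of the two benzyl aryl ethers under neutral conditions; the methyl ethers and the tetrasubstituted, conjugated C2–C3 double bond of the chromone should not be reduced at one atmosphere, and the product needs only filtration under inert gas.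

## Compound list

1 | 2,6-dimethoxyphenol (syringol) | COc1cccc(OC)c1O | starting material
2 | 2-(benzyloxy)-1,3-dimethoxybenzene | COc1cccc(OC)c1OCc1ccccc1 | intermediate
3 | 2-(benzyloxy)-4-bromo-1,3-dimethoxybenzene | COc1ccc(Br)c(OC)c1OCc1ccccc1 | intermediate
4 | [3-(benzyloxy)-2,4-dimethoxyphenyl]lithium | [Li]c1ccc(OC)c(OCc2ccccc2)c1OC | intermediate
5 | dimethyl [3-(benzyloxy)-2,4-dimethoxyphenyl]boronate | COB(OC)c1ccc(OC)c(OCc2ccccc2)c1OC | intermediate
6 | 3-(benzyloxy)-2,4-dimethoxyphenol | COc1ccc(O)c(OC)c1OCc1ccccc1 | intermediate
7 | 3-(benzyloxy)-6-bromo-2,4-dimethoxyphenol | COc1cc(Br)c(O)c(OC)c1OCc1ccccc1 | intermediate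
8 | 2,4-bis(benzyloxy)-1-bromo-3,5-dimethoxybenzene | COc1cc(Br)c(OCc2ccccc2)c(OC)c1OCc1ccccc1 | intermediate
9 | methoxyacetyl chloride | COCC(Cl)=O | starting material
10 | N,2-dimethoxy-N-methylacetamide | COCC(=O)N(C)OC | intermediate
11 | [2,4-bis(benzyloxy)-3,5-dimethoxyphenyl]lithium | [Li]c1cc(OC)c(OCc2ccccc2)c(OC)c1OCc1ccccc1 | intermediate
12 | 1-[2,4-bis(benzyloxy)-3,5-dimethoxyphenyl]-2-methoxyethan-1-one | COCC(=O)c1cc(OC)c(OCc2ccccc2)c(OC)c1OCc1ccccc1 | intermediate
13 | 2-hydroxy-4-methoxybenzoic acid | COc1ccc(C(=O)O)c(O)c1 | starting material
14 | 2-hydroxy-4-methoxy-5-(sulfooxy)benzoic acid (present as its salt) | COc1cc(O)c(C(=O)O)cc1OS(=O)(=O)O | intermediate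
15 | 2,5-dihydroxy-4-methoxybenzoic acid | COc1cc(O)c(C(=O)O)cc1O | intermediate
16 | 4-methoxy-2,5-bis(pivaloyloxy)benzoic pivalic anhydride | COc1cc(OC(=O)C(C)(C)C)c(C(=O)OC(=O)C(C)(C)C)cc1OC(=O)C(C)(C)C | intermediate
17 | 4-methoxy-2,5-bis(pivaloyloxy)benzoic acid | COc1cc(OC(=O)C(C)(C)C)c(C(=O)O)cc1OC(=O)C(C)(C)C | intermediate
18 | 4-methoxy-2,5-bis(pivaloyloxy)benzoyl chloride | COc1cc(OC(=O)C(C)(C)C)c(C(Cl)=O)cc1OC(=O)C(C)(C)C | intermediate
19 | 1-[2,4-bis(benzyloxy)-3,5-dimethoxyphenyl]-2-methoxy-3-[4-methoxy-2,5-bis(pivaloyloxy)phenyl]propane-1,3-dione, as its (E)-enol | COc1cc(C(=O)/C(OC)=C(/c2cc(OC(=O)C(C)(C)C)c(OC)cc2OC(=O)C(C)(C)C)O)c(OCc2ccccc2)c(OC)c1OCc1ccccc1 | intermediate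
20 | 2-[5,7-bis(benzyloxy)-3,6,8-trimethoxy-4-oxo-4H-chromen-2-yl]-5-methoxy-1,4-phenylene bis(2,2-dimethylpropanoate) | COc1cc(OC(=O)C(C)(C)C)c(-c2oc3c(OC)c(OCc4ccccc4)c(OC)c(OCc4ccccc4)c3c(=O)c2OC)cc1OC(=O)C(C)(C)C | intermediate
21 | 5,7-bis(benzyloxy)-2-(2,5-dihydroxy-4-methoxyphenyl)-3,6,8-trimethoxy-4H-chromen-4-one | COc1cc(O)c(-c2oc3c(OC)c(OCc4ccccc4)c(OC)c(OCc4ccccc4)c3c(=O)c2OC)cc1O | intermediate
22 | 5,7-dihydroxy-2-(2,5-dihydroxy-4-methoxyphenyl)-3,6,8-trimethoxy-4H-chromen-4-one | COc1cc(O)c(-c2oc3c(OC)c(O)c(OC)c(O)c3c(=O)c2OC)cc1O | target

## Step count and least certain steps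

Total step count: 14. Longest linear sequence: 10 steps (steps 1, 2, 3, 4, 5, 7, 11, 12, 13, 14); steps 6 and 8–10 are side branches.

**Step 12 (key step, beyond known chemistry).**
- What may go wrong: over-oxidation of the product; oxidation at the enol carbon C3 with trapping by the solvent or cleavage of the dicarbonyl unit in place of C–O closure; loss of a benzyl group by ipso attack at C5 or by benzylic oxidation.
- Why: ring A of 20 stays electron-rich, and the 2-methoxy enol is itself an easily oxidised π system.
- Fallback (known chemistry): it sets out from 12 and comes back at 20.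
  - Ring bromination of 12 at its only aromatic C–H with NBS in MeCN should give 1-[2,4-bis(benzyloxy)-6-bromo-3,5-dimethoxyphenyl]-2-methoxyethan-1-one F1.
  - C-acylation of F1 with 18 under the conditions of step 11 should give 1-[2,4-bis(benzyloxy)-6-bromo-3,5-dimethoxyphenyl]-2-methoxy-3-[4-methoxy-2,5-bis(pivaloyloxy)phenyl]propane-1,3-dione F2.
  - An intramolecular Ullmann-type O-arylation of the enolate of F2 (CuI, 1,10-phenanthroline, K3PO4, toluene, 100 °C), a known way from 1-(2-haloaryl)-1,3-diketones to chromones, should close the O1–C8a bond to 20.
  - The bond formed is the same, but the carbon is activated by a halogen and a copper catalyst in place of the anode.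

**Step 4.**
- What may go wrong: bromination at the C–H ortho to the C4 methoxy group instead of ortho to the hydroxyl, or oxidation of the para-alkoxyphenol to a quinone.
- Why: both free positions of 6 are activated, and a hydroquinone monoether is easily oxidised by electrophilic halogen.
- Fallback: it sets out from 6 and comes back at 12, so that steps 5 and 7 are not needed.
  - Magnesium-mediated ortho-formylation (MgCl2, Et3N, paraformaldehyde, MeCN, reflux), which can only occur next to the phenoxide oxygen, should give 4-(benzyloxy)-2-hydroxy-3,5-dimethoxybenzaldehyde F3.
  - Benzylation (BnBr, K2CO3, DMF) should give 2,4-bis(benzyloxy)-3,5-dimethoxybenzaldehyde F4.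
  - Addition of MeOCH2MgCl in THF at −20 °C should give racemic 1-[2,4-bis(benzyloxy)-3,5-dimethoxyphenyl]-2-methoxyethan-1-ol F5.
  - Oxidation of F5 with Dess–Martin periodinane should give 12.

**Step 8.**
- What may go wrong: low conversion and oxidative degradation.
- Why: the Elbs reaction usually stops at partial conversion, and any hydroquinone set free too early is oxidised by remaining persulfate more easily than 13 is.
- Fallback: it sets out from 13 and comes back at 15.
  - Bromination (Br2, AcOH) para to the hydroxyl and ortho to the methoxy group should give 5-bromo-2-hydroxy-4-methoxybenzoic acid F6.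
  - Copper-catalysed hydroxylation of the aryl bromide (CuI, aq. NaOH, 100 °C, argon), the classical route from 5-halosalicylic acids to gentisic acids, should give 15.

**Step 11.**
- What may go wrong: cleavage of the benzyl ether ortho to the ketone by chelated MgBr2, O-acylation, or transfer of the ortho pivaloyl group onto the enolate.
- Why: the ketone carbonyl and the ortho benzyloxy oxygen form a chelate with the Lewis acid, and the product enolate sits next to an aryl ester.
- Fallback: it sets out from 17 and 12 and comes back at 19.
  - 17 is converted with 1H-benzotriazole and SOCl2 in CH2Cl2 into 1-[4-methoxy-2,5-bis(pivaloyloxy)benzoyl]-1H-benzotriazole F7.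
  - The lithium enolate of 12 (LiN(SiMe3)2, THF, −78 °C) is acylated on carbon by F7 to give 19, without any Lewis acid and at low temperature.

## Further compounds

F1 | step 12 | 1-[2,4-bis(benzyloxy)-6-bromo-3,5-dimethoxyphenyl]-2-methoxyethan-1-one | COCC(=O)c1c(Br)c(OC)c(OCc2ccccc2)c(OC)c1OCc1ccccc1
F2 | step 12 | 1-[2,4-bis(benzyloxy)-6-bromo-3,5-dimethoxyphenyl]-2-methoxy-3-[4-methoxy-2,5-bis(pivaloyloxy)phenyl]propane-1,3-dione (diketo form, C2 labile) | COc1cc(OC(=O)C(C)(C)C)c(C(=O)C(OC)C(=O)c2c(Br)c(OC)c(OCc3ccccc3)c(OC)c2OCc2ccccc2)cc1OC(=O)C(C)(C)C
F3 | step 4 | 4-(benzyloxy)-2-hydroxy-3,5-dimethoxybenzaldehyde | COc1cc(C=O)c(O)c(OC)c1OCc1ccccc1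
F4 | step 4 | 2,4-bis(benzyloxy)-3,5-dimethoxybenzaldehyde | COc1cc(C=O)c(OCc2ccccc2)c(OC)c1OCc1ccccc1
F5 | step 4 | 1-[2,4-bis(benzyloxy)-3,5-dimethoxyphenyl]-2-methoxyethan-1-ol (racemic) | COCC(O)c1cc(OC)c(OCc2ccccc2)c(OC)c1OCc1ccccc1
F6 | step 8 | 5-bromo-2-hydroxy-4-methoxybenzoic acid | COc1cc(O)c(C(=O)O)cc1Br
F7 | step 11 | 1-[4-methoxy-2,5-bis(pivaloyloxy)benzoyl]-1H-benzotriazole | COc1cc(OC(=O)C(C)(C)C)c(C(=O)n2nnc3ccccc32)cc1OC(=O)C(C)(C)C
A1 | alternative 1 | (Z)-3-[2,5-bis(benzyloxy)-4-methoxyphenyl]-2-methoxy-1-(2,4,6-trihydroxy-3,5-dimethoxyphenyl)prop-2-en-1-one | COc1c(O)c(OC)c(O)c(C(=O)/C(OC)=C/c2cc(OCc3ccccc3)c(OC)cc2OCc2ccccc2)c1O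
A2 | alternative 1 | 6-{(3Z)-4-[2,5-bis(benzyloxy)-4-methoxyphenyl]-3-methoxy-2-oxobut-3-en-1-yl}-4-hydroxy-3,5-dimethoxy-2H-pyran-2-one | O=C1OC(CC(=O)/C(OC)=C/c2cc(OCc3ccccc3)c(OC)cc2OCc2ccccc2)=C(OC)C(O)=C1OC
A3 | alternative 2 | 2-[5,7-bis(benzyloxy)-3,6,8-trimethoxy-4-oxo-4H-chromen-2-yl]-5-methoxy-1,4-benzoquinone | COC1=CC(=O)C(=CC1=O)c1oc2c(OC)c(OCc3ccccc3)c(OC)c(OCc3ccccc3)c2c(=O)c1OC
A4 | alternative 2 | 5,7-bis(benzyloxy)-2-ethynyl-3,6,8-trimethoxy-4H-chromen-4-one | C#Cc1oc2c(OC)c(OCc3ccccc3)c(OC)c(OCc3ccccc3)c2c(=O)c1OC
A5 | alternative 2 | pentacarbonyl(1,2-dimethoxyprop-2-en-1-ylidene)chromium, (CO)5Cr=C(OMe)C(OMe)=CH2 | COC(=C)C(OC)=[Cr](=C=O)(=C=O)(=C=O)(=C=O)=C=O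
A6 | alternative 3 | 7-(benzyloxy)-2-[2,5-bis(benzyloxy)-4-methoxyphenyl]-6,8-dimethoxy-4-oxo-4H-chromen-5-yl pivalate | COc1cc(OCc2ccccc2)c(-c2cc(=O)c3c(OC(=O)C(C)(C)C)c(OC)c(OCc4ccccc4)c(OC)c3o2)cc1OCc1ccccc1
A7 | alternative 3 | 3-(benzyloxy)-2,4-dimethoxy-5-(pivaloyloxy)-6-(trimethylsilyl)phenyl trifluoromethanesulfonate | COc1c(OCc2ccccc2)c(OC)c(OS(=O)(=O)C(F)(F)F)c([Si](C)(C)C)c1OC(=O)C(C)(C)C
A8 | alternative 3 | 3-[2,5-bis(benzyloxy)-4-methoxyphenyl]prop-2-ynoic acid | COc1cc(OCc2ccccc2)c(C#CC(=O)O)cc1OCc1ccccc1
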